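## The problem

Compound 22 (C33H26O6) is a trimer of 8-methoxynaphthalen-1-ol (7). The central naphthol carries one terminal unit (ring system A) on C2 through a 2,2' bond, ortho to both hydroxyls, and the other (ring system C) on C4 through a 4,4' bond, para to both hydroxyls. Because the three units have the same substitution, the task is regiochemical: each biaryl bond must sit at a defined ortho or para carbon, which direct oxidative coupling of 7 cannot guarantee, and symmetric dimers bring a desymmetrisation problem of their own. There is no stereocentre and neither biaryl axis is configurationally defined in the target, so no stereocontrol is needed; the two bridgehead stereocentres made on the way arise as a racemate, with relative configuration dictated by the bicycle, and vanish in the last step. The free peri-methoxy naphthols are electron-rich and prone to oxidation and further coupling, and the aryl methyl ethers must survive, so the hydroxyls stay masked until a final step that is non-oxidative and free of strong Lewis acids. The enabling feature lies in ring system C: C4 (bearing the central naphthyl) and C1 (bearing OH) are the 1,4-carbons of one benzenoid ring, and the methoxyl on C8 is peri to C1. These two carbons map onto the two furan carbons of a 1-aryl-4-methoxyisobenzofuran, C2 and C3 onto a two-carbon acetylene equivalent, and the furan oxygen onto the naphthol oxygen, so this ring can be built by a Diels–Alder reaction on a central unit that already carries ring system A.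

## Retrosynthesis

**22 from 21.** No carbon–carbon bond is cut. The naphthol ring of ring system C is traced back to the 1,4-epoxy-1,4-dihydronaphthalene 21, whose oxygen bridge still joins the aryl-bearing carbon to the future hydroxyl carbon. The two remaining hydroxyls are masked as methoxymethyl ethers. Forward, one acid treatment has to open the bridge at the tertiary, aryl-bearing bridgehead (so that oxygen stays next to the methoxy-bearing ring carbon) and also remove both acetals. Methoxymethyl is preferred to benzyl because it saves a separate hydrogenolysis and because it is the directing group needed to make 10.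

**21 from 17 and 18.** The two C–C bonds between the bridgeheads and the CH=CH unit are cut. This leads back through the sulfinyl cycloadduct 20 to the isobenzofuran 19 and phenyl vinyl sulfoxide 18, and 19 is the dehydration product of the keto alcohol 17. This cut is preferred to a cross-coupling of two finished naphthalenes because it needs no 4-functionalised monomer made selectively and makes the most hindered junction from an aryllithium and a carbonyl group. The forward step must generate a sensitive diene in the presence of its trap, and the adduct must lose sulfur without opening the bridge.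

**17 from 15 and 5.** The aryl–carbonyl bond is cut to give the aryllithium 16, made from the bromide 15, and 4-methoxyphthalide 5. The phthalide fixes the only regiochemical relation that matters later: its CH2, the future CH bridgehead and hydroxyl carbon, lies next to the methoxyl. The forward reaction is a single addition of a hindered aryllithium to a lactone.

**5 from 1.** The lactone C–O bond and the benzylic C–Br bond are traced back through the hydroxy ester 4, the bromide 3 and the ester 2 to 3-methoxy-2-methylbenzoic acid 1. Only a benzylic bromination and a lactonisation are required.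

**15 from 12 and 10.** The 2,2' bond is cut to give the arylzinc 14 (from the dibromide 12 through the arylmagnesium 13) and the iodide 10. The alternative is a symmetric dimer such as F6 followed by bromination of one of two equivalent rings. That is shorter, but it is statistical and gives mono-, di- and non-brominated biaryls that differ only by bromine and would be hard to separate. In the cross-coupling the para bromine is placed before the biaryl bond exists. The forward step needs exchange only at the bromine ortho to the acetal oxygen, and coupling only at iodine.

**10 and 12 from 7; 7 from 6.** The iodide 10 comes from the ether 8 by lithiation next to the acetal (aryllithium 9). The dibromide 12 comes from the dibromonaphthol 11. Both start from 7, the monomethyl ether of naphthalene-1,8-diol 6. Bromination is done on the free naphthol because only a free hydroxyl directs both halogens into its own ring.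

## Roads not taken

**Alternative 1: twofold aryne Diels–Alder on a C8 bis-dienol ether.** The cut removes, in both 4,4'-linked units, the bonds from the oxygenated ring to the methoxy-bearing ring. Forward, two equivalents of the aryne released by fluoride from A3 would add to the terminal siloxydiene units of the tetraene A2. Dehydrogenation in the same flask would give the bis-silyl ether A1 of the 4,4'-dimer. In convergence this road is better than the chosen one: two rings and four C–C bonds form in one operation from a symmetrical chain, and the electronic bias of the aryne matches the required peri relation. Its weak points are these: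
- A conjugated tetraene also offers its internal diene.
- Acyclic dienes give ene and [2+2] products with arynes.
- Regioselectivity must hold twice.
- A1 is symmetric, so attaching ring system A at C2 of only one unit brings back a statistical desymmetrisation and leaves the 2,2' bond still to be made.

The chosen plan is longer, but each regiochemical relation is fixed by a halogen position or by the phthalide.

**Alternative 2: aryl Grignard addition to a naphthalyne with oxidation.** The cut is the 2,2' bond together with the C1–O bond of ring system A. Forward, the bis(methoxymethyl) ether A6 of the 4,4'-dimer would be metalated at C2 of one unit and added to the naphthalyne released from the iodo sulfonate A5. The resulting arylmagnesium would be borylated and oxidised to give A4, one deprotection from 22. Its merits are a transition-metal-free formation of the ortho–ortho bond, installation of the last hydroxyl in the same flask, and a very short endgame, shorter than the chosen one. Its weak points are these: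
- A6 itself needs a selective para–para coupling of 7.
- Its mono-metalation is again statistical.
- A hindered ortho-alkoxy aryl Grignard must add at C2 of an aryne bearing a peri methoxyl.
- A5 needs an ortho-selective iodination of 7.

The chosen plan sets against this a catalytic cross-coupling whose regiochemistry is written into the halides, and it never needs the 4,4'-dimer.

**Alternative 3: chlorocarbene ring expansion of a siloxyindene.** The cut is C1–C2 and C2–C3 of the central ring. Forward, the carbene released on heating the diazirine A8 would cyclopropanate the siloxyindene A9. Opening of the chlorocyclopropane with loss of HCl would give the central naphthol silyl ether A7, with both terminal units in place. In regiochemical security it equals the chosen plan, and it is fully convergent in three fragments with no halogen differentiation on the central ring. Its weak points are these: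
- A9 needs a 3-aryl-7-methoxyindanone made by its own sequence.
- A8 needs hypohalite oxidation of an amidine on a naphthalene ring that is easily chlorinated.
- An ortho-alkoxy arylcarbene must add to a trisubstituted, aryl-flanked enol ether in competition with dimerisation and insertion.

The chosen plan has a more reactive diene and a simple dienophile in its key step and shorter routes to both partners.

Key step: step 11

Remark on the chemistry: naphthalene-1,8-diol (6) is taken as a purchasable material, and 17 is drawn in its open keto alcohol form although it may exist largely as its cyclic hemiketal form, which is treated as the same compound. In the names of 19–21, Ar = 5-methoxy-4-(methoxymethoxy)-3-[8-methoxy-1-(methoxymethoxy)naphthalen-2-yl]naphthalen-1-yl.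

## Route

Step 1
Reactants: 1 3-methoxy-2-methylbenzoic acid
Product: 2 methyl 3-methoxy-2-methylbenzoate
Conditions: MeOH, H2SO4 (cat.), reflux
Reagents that add atoms: methanol, CO
Why: Fischer esterification; the ester is needed so that the carboxyl group does not interfere with the radical bromination and can later close the lactone.

Step 2
Reactants: 2 methyl 3-methoxy-2-methylbenzoate
Product: 3 methyl 2-(bromomethyl)-3-methoxybenzoate
Conditions: NBS (1.05 equiv), AIBN (cat.), PhCF3, 80 °C
Reagents that add atoms: N-bromosuccinimide, O=C1CCC(=O)N1Br
Why: Wohl–Ziegler bromination at the only benzylic position; radical conditions in a non-polar solvent should suppress electrophilic ring bromination.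

Step 3
Reactants: 3 methyl 2-(bromomethyl)-3-methoxybenzoate
Product: 5 4-methoxyphthalide (4-methoxy-3H-2-benzofuran-1-one), via methyl 2-(hydroxymethyl)-3-methoxybenzoate 4 (not isolated)
Conditions: H2O/1,4-dioxane (1:1), reflux
Reagents that add atoms: water, O
Why: Solvolysis of the benzylic bromide followed by spontaneous five-ring lactonisation of the hydroxy ester; the CH2 of the lactone ends up next to the methoxy-bearing carbon, as the later steps require.

Step 4
Reactants: 6 naphthalene-1,8-diol
Product: 7 8-methoxynaphthalen-1-ol
Conditions: MeI (1.1 equiv), K2CO3 (1 equiv), acetone, reflux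
Reagents that add atoms: iodomethane, CI
Why: Williamson etherification that should stop at the monoether, because the remaining hydroxyl is tied up in a hydrogen bond to the new peri methoxyl and is much less acidic.

Step 5
Reactants: 7 8-methoxynaphthalen-1-ol
Product: 8 1-methoxy-8-(methoxymethoxy)naphthalene
Conditions: NaH, MOMCl, DMF, 0 °C to rt
Reagents that add atoms: chloromethyl methyl ether, COCCl
Why: Williamson-type acetalisation; full deprotonation with NaH breaks the intramolecular hydrogen bond that makes this naphthol sluggish with weaker bases.

Step 6
Reactants: 8 1-methoxy-8-(methoxymethoxy)naphthalene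
Product: 10 2-iodo-8-methoxy-1-(methoxymethoxy)naphthalene, via 2-lithio-8-methoxy-1-(methoxymethoxy)naphthalene 9 (not isolated)
Conditions: n-BuLi, TMEDA, Et2O, 0 °C; then I2, THF, −78 °C to rt
Reagents that add atoms: iodine, II
Why: Directed ortho-metalation; the chelating acetal outranks the methoxyl as director and has C2 as its only free ortho position, and iodine quenches the aryllithium at that carbon.

Step 7
Reactants: 7 8-methoxynaphthalen-1-ol
Product: 11 2,4-dibromo-8-methoxynaphthalen-1-ol
Conditions: NBS (2.05 equiv), MeCN (anhydrous), 0 °C to rt, dark
Reagents that add atoms: N-bromosuccinimide, O=C1CCC(=O)N1Br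
Why: Electrophilic aromatic bromination; the free hydroxyl activates its own ortho and para carbons far more than the methoxyl activates the other ring, and exclusion of water avoids oxidation to a bromoquinone.

Step 8
Reactants: 11 2,4-dibromo-8-methoxynaphthalen-1-ol
Product: 12 2,4-dibromo-8-methoxy-1-(methoxymethoxy)naphthalene
Conditions: NaH, MOMCl, DMF, 0 °C to rt
Reagents that add atoms: chloromethyl methyl ether, COCCl
Why: Williamson-type acetalisation of the hindered, acidic dibromonaphthol through its sodium salt.

Step 9
Reactants: 12 2,4-dibromo-8-methoxy-1-(methoxymethoxy)naphthalene; 10 2-iodo-8-methoxy-1-(methoxymethoxy)naphthalene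
Product: 15 4-bromo-8,8'-dimethoxy-1,1'-bis(methoxymethoxy)-2,2'-binaphthalene, via 4-bromo-8-methoxy-1-(methoxymethoxy)naphthalen-2-ylmagnesium chloride 13 (not isolated), via 4-bromo-8-methoxy-1-(methoxymethoxy)naphthalen-2-ylzinc chloride 14 (not isolated)
Conditions: 12, iPrMgCl·LiCl (1.0 equiv), THF, −15 to 0 °C; ZnCl2, 0 °C to rt; then 10, Pd(PPh3)4 (5 mol %), THF, 50 °C
Reagents that add atoms: none
Why: Bromine–magnesium exchange is expected only at the bromine ortho to the chelating acetal oxygen, as with other 2,4-dibromoaryl ethers; after transmetalation to zinc, a Negishi coupling follows in which zerovalent palladium with PPh3 inserts into the C–I bond of 10 much faster than into the electron-rich C4–Br bonds of 14 and 15, so the para bromine should survive.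

Step 10
Reactants: 15 4-bromo-8,8'-dimethoxy-1,1'-bis(methoxymethoxy)-2,2'-binaphthalene; 5 4-methoxyphthalide
Product: 17 [2-(hydroxymethyl)-3-methoxyphenyl]{5-methoxy-4-(methoxymethoxy)-3-[8-methoxy-1-(methoxymethoxy)naphthalen-2-yl]naphthalen-1-yl}methanone, via 4-lithio-8,8'-dimethoxy-1,1'-bis(methoxymethoxy)-2,2'-binaphthalene 16 (not isolated)
Conditions: n-BuLi (1.05 equiv), THF, −78 °C; then 5, −78 to −40 °C; aq. NH4Cl
Reagents that add atoms: none
Why: Bromine–lithium exchange followed by 1,2-addition of the aryllithium to the lactone carbonyl; the tetrahedral lithium alkoxide should persist at low temperature, so a second addition to the hindered diaryl ketone is not expected, and work-up gives 17 in ring–chain equilibrium with its hemiketal form.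

Step 11
Reactants: 17 keto alcohol from step 10; 18 racemic phenyl vinyl sulfoxide
Product: 21 racemic 1-Ar-5-methoxy-1,4-dihydro-1,4-epoxynaphthalene (relative configuration fixed by the oxygen bridge; one enantiomer drawn), via 1-Ar-4-methoxyisobenzofuran 19 (not isolated), via sulfinyl cycloadduct 20 (not isolated)
Conditions: 18 (5 equiv), AcOH (0.2 equiv), PhMe, 80 °C; then NaHCO3 (s), 110 °C
Reagents that add atoms: none
Why: Acetic acid ionises the hemiketal form of 17 to a diaryl oxocarbenium ion, and loss of a proton from the neighbouring OCH2 (a 1,4-elimination of water) gives the o-quinoid isobenzofuran 19, a diene reactive enough to add to the modest dienophile 18 below the temperature at which sulfoxides eliminate. The six-membered ring is closed by an intermolecular, concerted, suprafacial [4+2] cycloaddition (Diels–Alder) that forms both new C–C bonds, from the two furan alpha carbons of 19 to the two vinyl carbons of 18, and gives 20 as a mixture of regio- and stereoisomers. On further heating every isomer of 20 has a hydrogen on the adjacent CH2 that is cis to sulfur on the rigid bicycle, so a thermal syn (Ei) elimination of benzenesulfenic acid leaves the ring alkene of 21, while the bridgehead hydrogens cannot take part. The closest known reaction types are the trapping of isobenzofurans generated from aryllithium–phthalide adducts with alkenes and the use of phenyl vinyl sulfoxide as an acetylene equivalent in Diels–Alder reactions. The two new stereocentres are the bridgeheads; their relative configuration is fixed by the oxygen bridge because both diene termini react on the same face, nothing induces absolute configuration, so 21 is racemic, and both centres are removed in step 12. The only selectivity that matters is that the methoxyl lies next to the CH bridgehead, which is already set by phthalide 5; the orientation and endo or exo sense of the sulfoxide are irrelevant because sulfur is lost, and the naphthalene rings are not competitive dienes. NaHCO3 is added before the hot stage so that acetic acid cannot open the new bridge, and any 21 that isomerises early would only give the naphthol that step 12 produces in any case.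

Step 12
Reactants: 21 racemic 1-Ar-5-methoxy-1,4-dihydro-1,4-epoxynaphthalene
Product: 22 4-(4-hydroxy-5-methoxynaphthalen-1-yl)-2-(1-hydroxy-8-methoxynaphthalen-2-yl)-8-methoxynaphthalen-1-ol (target)
Conditions: HCl (3 M in MeOH)/THF, degassed, Ar, 45 °C
Reagents that add atoms: none
Why: Acid-catalysed isomerisation of a 1,4-epoxy-1,4-dihydronaphthalene to a 1-naphthol: the protonated bridge should ionise at the tertiary, allylic bridgehead whose naphthyl group carries a para oxygen, a 1,2-hydride shift from the other bridgehead gives the protonated 4-aryl-2H-naphthalen-1-one, and enolisation gives the naphthol with its oxygen peri to the methoxyl. The same methanolic acid transacetalises both methoxymethyl ethers, and no stereocentre remains.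

## Compound list

1 | 3-methoxy-2-methylbenzoic acid | Cc1c(OC)cccc1C(=O)O | starting material
2 | methyl 3-methoxy-2-methylbenzoate | Cc1c(OC)cccc1C(=O)OC | intermediate
3 | methyl 2-(bromomethyl)-3-methoxybenzoate | BrCc1c(OC)cccc1C(=O)OC | intermediate
4 | methyl 2-(hydroxymethyl)-3-methoxybenzoate | OCc1c(OC)cccc1C(=O)OC | intermediate (not isolated)
5 | 4-methoxyphthalide (4-methoxy-3H-2-benzofuran-1-one) | O=C1OCc2c(OC)cccc12 | intermediate
6 | naphthalene-1,8-diol | Oc1cccc2cccc(O)c12 | starting material
7 | 8-methoxynaphthalen-1-ol | COc1cccc2cccc(O)c12 | intermediate
8 | 1-methoxy-8-(methoxymethoxy)naphthalene | COCOc1cccc2cccc(OC)c12 | intermediate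
9 | 2-lithio-8-methoxy-1-(methoxymethoxy)naphthalene | COCOc1c([Li])ccc2cccc(OC)c12 | intermediate (not isolated)
10 | 2-iodo-8-methoxy-1-(methoxymethoxy)naphthalene | COCOc1c(I)ccc2cccc(OC)c12 | intermediate
11 | 2,4-dibromo-8-methoxynaphthalen-1-ol | COc1cccc2c(Br)cc(Br)c(O)c12 | intermediate
12 | 2,4-dibromo-8-methoxy-1-(methoxymethoxy)naphthalene | COCOc1c(Br)cc(Br)c2cccc(OC)c12 | intermediate
13 | 4-bromo-8-methoxy-1-(methoxymethoxy)naphthalen-2-ylmagnesium chloride | COCOc1c([Mg]Cl)cc(Br)c2cccc(OC)c12 | intermediate (not isolated)
14 | 4-bromo-8-methoxy-1-(methoxymethoxy)naphthalen-2-ylzinc chloride | COCOc1c([Zn]Cl)cc(Br)c2cccc(OC)c12 | intermediate (not isolated)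
15 | 4-bromo-8,8'-dimethoxy-1,1'-bis(methoxymethoxy)-2,2'-binaphthalene | COCOc1c(-c2ccc3cccc(OC)c3c2OCOC)cc(Br)c2cccc(OC)c12 | intermediate
16 | 4-lithio-8,8'-dimethoxy-1,1'-bis(methoxymethoxy)-2,2'-binaphthalene | COCOc1c(-c2ccc3cccc(OC)c3c2OCOC)cc([Li])c2cccc(OC)c12 | intermediate (not isolated)
17 | [2-(hydroxymethyl)-3-methoxyphenyl]{5-methoxy-4-(methoxymethoxy)-3-[8-methoxy-1-(methoxymethoxy)naphthalen-2-yl]naphthalen-1-yl}methanone (open form of the hemiketal) | OCc1c(OC)cccc1C(=O)c1cc(-c2ccc3cccc(OC)c3c2OCOC)c(OCOC)c2c(OC)cccc12 | intermediate
18 | phenyl vinyl sulfoxide (racemic) | C=CS(=O)c1ccccc1 | starting material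
19 | 1-Ar-4-methoxyisobenzofuran (4-methoxy-1-Ar-2-benzofuran) | COc1cccc2c(-c3cc(-c4ccc5cccc(OC)c5c4OCOC)c(OCOC)c4c(OC)cccc34)occ12 | intermediate (not isolated)
20 | 1-Ar-5-methoxy-3-(phenylsulfinyl)-1,2,3,4-tetrahydro-1,4-epoxynaphthalene (racemic; mixture of regio- and stereoisomers, one regioisomer drawn, sulfinyl carbon and sulfur undefined) | COc1cccc2c1[C@H]1C(S(=O)c3ccccc3)C[C@]2(c3cc(-c4ccc5cccc(OC)c5c4OCOC)c(OCOC)c4c(OC)cccc34)O1 | intermediate (not isolated)
21 | 1-Ar-5-methoxy-1,4-dihydro-1,4-epoxynaphthalene (racemic, one enantiomer drawn) | COc1cccc2c1[C@H]1C=C[C@]2(c3cc(-c4ccc5cccc(OC)c5c4OCOC)c(OCOC)c4c(OC)cccc34)O1 | intermediate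
22 | 4-(4-hydroxy-5-methoxynaphthalen-1-yl)-2-(1-hydroxy-8-methoxynaphthalen-2-yl)-8-methoxynaphthalen-1-ol | COc1cccc2ccc(-c3cc(-c4ccc(O)c5c(OC)cccc45)c4cccc(OC)c4c3O)c(O)c12 | target

## Step count and risks

Total step count: 12. Longest linear sequence: 7 steps (steps 4, 7, 8, 9, 10, 11, 12, from 6 to 22).

**Step 11 (key step).** Three events share one flask, and the likeliest failures are these: oligomerisation or oxidation of the isobenzofuran before the sluggish vinyl sulfoxide traps it; incomplete syn-elimination from the strained bicycle; and re-addition of benzenesulfenic acid to the new strained alkene or acid-induced opening of the bridge during the hot stage. The fallback sets out from 17 and returns at 21. Compound 17 is dehydrated as before, but in the presence of the far more reactive (E)-1,2-bis(phenylsulfonyl)ethene, to give the isolable trans-2,3-bis(phenylsulfonyl)-1-Ar-5-methoxy-1,2,3,4-tetrahydro-1,4-epoxynaphthalene F1. Reductive elimination of both sulfonyl groups with Na/Hg amalgam in NaH2PO4-buffered MeOH/THF at −20 °C then gives 21 with no thermal or acidic stage.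

**Step 12.** The peri methoxyl is ortho to the ring carbon bearing the CH bridgehead and stabilises ionisation there. Ionisation at this wrong bridgehead, followed by a 1,2-aryl shift, would give a 2-aryl-1-naphthol skeleton. Formaldehyde-derived alkylation of the liberated naphthols, acid-promoted closure of the 2,2'-diol to a furan, and air oxidation of the product are further ways to lose material. The fallback gives up the cycloaddition for this bond and is kept only as insurance; it sets out from 15 and 12 and returns at 22. Miyaura borylation of 15 (B2pin2, PdCl2(dppf), KOAc, dioxane, 90 °C) gives 2-[8,8'-dimethoxy-1,1'-bis(methoxymethoxy)-2,2'-binaphthalen-4-yl]-4,4,5,5-tetramethyl-1,3,2-dioxaborolane F2. Selective exchange of the ortho bromine of 12 with iPrMgCl·LiCl and protonation with MeOH gives 4-bromo-8-methoxy-1-(methoxymethoxy)naphthalene F3. Suzuki–Miyaura coupling of F2 with F3 (Pd(OAc)2, SPhos, K3PO4, toluene/H2O, 90 °C) gives the tris(methoxymethyl) ether of the target F4, and HCl in MeOH removes the three acetals to give 22.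

**Step 9.** Exchange at the para bromine, or insertion of palladium into C–Br bonds once the iodide runs low, would give regioisomeric or oligomeric biaryls. The fallback sets out from 10 and returns at 15. Ullmann homocoupling of 10 (Cu powder, DMF, 130 °C) gives 8,8'-dimethoxy-1,1'-bis(methoxymethoxy)-2,2'-binaphthalene F5, and HCl in MeOH gives 8,8'-dimethoxy-2,2'-binaphthalene-1,1'-diol F6. NBS (0.9 equiv, MeCN, −20 °C) brominates one ring para to its hydroxyl to give 4-bromo-8,8'-dimethoxy-2,2'-binaphthalene-1,1'-diol F7, which is separated from unchanged F6 and dibromide. NaH and MOMCl then give 15. This path is statistical at the bromination, which is why it is not the first choice.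

**Step 10.** Deprotonation of the acidic benzylic CH2 of the phthalide by the hindered aryllithium, or butylation of 16 by the 1-bromobutane formed in the exchange, would return debrominated or alkylated biaryl instead of 17. The fallback sets out from 5 and 15 and returns at 17. Ring opening of 5 with MeNH(OMe)·HCl and AlMe3 gives 2-(hydroxymethyl)-N,3-dimethoxy-N-methylbenzamide F8, and TBSCl with imidazole gives its tert-butyldimethylsilyl ether F9. Addition of 16 (from 15 and n-BuLi) to this Weinreb amide gives the silyl-protected ketone F10 through a chelated tetrahedral intermediate, and Bu4NF removes the silyl group to give 17.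

## Further compounds

F1 | step 11 | trans-2,3-bis(phenylsulfonyl)-1-Ar-5-methoxy-1,2,3,4-tetrahydro-1,4-epoxynaphthalene (racemic) | COc1cccc2c1[C@H]1C(S(=O)(=O)c3ccccc3)C(S(=O)(=O)c3ccccc3)[C@]2(c3cc(-c4ccc5cccc(OC)c5c4OCOC)c(OCOC)c4c(OC)cccc34)O1
F2 | step 12 | 2-[8,8'-dimethoxy-1,1'-bis(methoxymethoxy)-2,2'-binaphthalen-4-yl]-4,4,5,5-tetramethyl-1,3,2-dioxaborolane | COCOc1c(-c2ccc3cccc(OC)c3c2OCOC)cc(B2OC(C)(C)C(C)(C)O2)c2cccc(OC)c12
F3 | step 12 | 4-bromo-8-methoxy-1-(methoxymethoxy)naphthalene | COCOc1ccc(Br)c2cccc(OC)c12
F4 | step 12 | tris(methoxymethyl) ether of the target | COCOc1c(-c2ccc3cccc(OC)c3c2OCOC)cc(-c2ccc(OCOC)c3c(OC)cccc23)c2cccc(OC)c12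
F5 | step 9 | 8,8'-dimethoxy-1,1'-bis(methoxymethoxy)-2,2'-binaphthalene | COCOc1c(-c2ccc3cccc(OC)c3c2OCOC)ccc2cccc(OC)c12
F6 | step 9 | 8,8'-dimethoxy-2,2'-binaphthalene-1,1'-diol | COc1cccc2ccc(-c3ccc4cccc(OC)c4c3O)c(O)c12
F7 | step 9 | 4-bromo-8,8'-dimethoxy-2,2'-binaphthalene-1,1'-diol | COc1cccc2ccc(-c3cc(Br)c4cccc(OC)c4c3O)c(O)c12
F8 | step 10 | 2-(hydroxymethyl)-N,3-dimethoxy-N-methylbenzamide | CON(C)C(=O)c1cccc(OC)c1CO
F9 | step 10 | 2-[(tert-butyldimethylsilyloxy)methyl]-N,3-dimethoxy-N-methylbenzamide | CON(C)C(=O)c1cccc(OC)c1CO[Si](C)(C)C(C)(C)C
F10 | step 10 | tert-butyldimethylsilyl ether of 17 | CC(C)(C)[Si](C)(C)OCc1c(OC)cccc1C(=O)c1cc(-c2ccc3cccc(OC)c3c2OCOC)c(OCOC)c2c(OC)cccc12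
A1 | alternative 1 | 8,8'-dimethoxy-4,4'-bis(tert-butyldimethylsilyloxy)-1,1'-binaphthalene | COc1cccc2c(-c3ccc(O[Si](C)(C)C(C)(C)C)c4c(OC)cccc34)ccc(O[Si](C)(C)C(C)(C)C)c12
A2 | alternative 1 | (1E,3E,5E,7E)-1,8-bis(tert-butyldimethylsilyloxy)octa-1,3,5,7-tetraene | CC(C)(C)[Si](C)(C)O/C=C/C=C/C=C/C=C/O[Si](C)(C)C(C)(C)C
A3 | alternative 1 | 3-methoxy-2-(trimethylsilyl)phenyl trifluoromethanesulfonate | COc1cccc(OS(=O)(=O)C(F)(F)F)c1[Si](C)(C)C
A4 | alternative 2 | target with the central and para-linked hydroxyls as methoxymethyl ethers | COc1cccc2ccc(-c3cc(-c4ccc(OCOC)c5c(OC)cccc45)c4cccc(OC)c4c3OCOC)c(O)c12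
A5 | alternative 2 | 2-iodo-8-methoxynaphthalen-1-yl 4-chlorobenzenesulfonate | COc1cccc2ccc(I)c(OS(=O)(=O)c3ccc(Cl)cc3)c12
A6 | alternative 2 | 8,8'-dimethoxy-4,4'-bis(methoxymethoxy)-1,1'-binaphthalene | COCOc1ccc(-c2ccc(OCOC)c3c(OC)cccc23)c2cccc(OC)c12
A7 | alternative 3 | tert-butyldimethylsilyl ether of the central naphthol with both terminal units as benzyl ethers | COc1cccc2c1c(O[Si](C)(C)C(C)(C)C)c(-c1ccc3cccc(OC)c3c1OCc1ccccc1)cc2-c1ccc(OCc2ccccc2)c2c(OC)cccc12
A8 | alternative 3 | 3-(1-benzyloxy-8-methoxynaphthalen-2-yl)-3-chloro-3H-diazirine | ClC1(c2ccc3cccc(OC)c3c2OCc2ccccc2)N=N1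
A9 | alternative 3 | 1-(4-benzyloxy-5-methoxynaphthalen-1-yl)-3-(tert-butyldimethylsilyloxy)-4-methoxy-1H-indene (racemic) | COc1cccc2c1C(O[Si](C)(C)C(C)(C)C)=CC2c1ccc(OCc2ccccc2)c2c(OC)cccc12
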